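The rate constants are invented.

The slowness here belongs to links going over to isomer of the product, with a relaxation half-life of 6.70 s, longer than the 0.20 s half-life of first end groups by their step in the south flask, so first count what reaches links at all.

the same everywhere: third end groups 0.250 equiv; time 50 s

| flask | first end groups | second end groups | remark |
|---|---|---|---|
| south | 10 mM | 0.900 equiv | everything together at the start |
| south-east | 10 mM | 0.900 equiv (fed, over 20 s) | all else is in the flask from the start; the feed brings no volume worth counting |
| north | 10 mM (fed, over 20 s) | 0.900 equiv | all else is in the flask from the start; the feed brings no volume worth counting |

    first end groups + second end groups → links (k1 = 390 /M/s)
    second end groups + third end groups → links of the second sort (k2 = 610 /M/s)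
    links ⇌ isomer of the product (K3 = 29, k3 = 0.10 /s)
    2 third end groups → self-condensation product (k4 = 350 /M/s)

- the flask that comes out highest in amount of isomer of the product, in percent of the first end groups charged, or "all alike" when all lie within 1.5 percentage points (south / south-east / north / all alike)
- isomer of the product at the end, in percent of the first end groups charged, south
- isomer of the product at the end, in percent of the first end groups charged, south-east
- isomer of the product at the end, in percent of the first end groups charged, north

- where a step has two of a species, its rate is k times that concentration squared, and two are used at each turn
- run time (south): 50 s

Reckon in fractions of the first end groups charged. Second end groups are the limiting reagent in these flasks, and third end groups take a share of them. Let x be the starting loss of third end groups by self-condensation over their starting loss to second end groups, with second end groups held at a steady level; integrating the two losses gives the charge of third end groups times the logarithm of one plus x, over x.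

In the south-east flask, set the standing level of second end groups to the feed rate over their rate of loss to first end groups: 1.15%. Then x is 24.9, and the toll, the fraction of second end groups lost to third end groups, is 3.27%.

Object that first end groups run down during the feed and lift that level. But third end groups have a self-condensation half-life of 0.571 s, shorter than the feed, so the early level is the one to use.

In the north flask, take second end groups as standing at their charge, so x is 0.319 and the toll 21.7%.

In the south flask, that held level fails: second end groups have a half-life of 0.178 s against first end groups as charged, while third end groups have one of 0.126 s against second end groups as charged. So place south between the other two.

Now multiply what remains by the equilibrium share, 96.7%. Object that relaxation is unfinished: taken, as an estimate, as made steadily over the feed, links still hold 1.90% of their way to go at the end. My reckoning is therefore 82.2% for south-east and 64.8% for north.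

The forecast names south-east, with 82.7% there, 69.6% in south and 65.5% in north, reasoning “So the yield of links is set first, then isomerised.” The flasks give 82.3% in south-east, 69.4% in south and 65.3% in north, which puts south-east highest.

Strike out the step to links of the second sort and the gap between south-east and north goes from 17 percentage points to −0.17 points; strike out self-condensation and it falls to 3.4 points, so the two steps make the gap together. South-east holds 2.99% as links of the second sort against the toll of 3.27%. Now take north with 1.50 equiv of second end groups: x is 0.191 and the toll 22.9%, which leaves more second end groups than first end groups charged, so reckon 94.9% isomer. That flask gives 94.7%.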